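- spring: starting material 1.1 M; partner 1.65 M; the very flask that is asked about, followed so far
- flask: starting material 1.1 M; partner 1.65 M; time 2.0 h

- spring (time / min: intermediate C / %, target / %): 4.00: 4, 0; 8.00: 14, 0; 20.0: 27, 1; 50.0: 53, 0

(readings scatter by 2 percentage points)

1. amount of intermediate C in percent of the starting material charged, at 25 min, 1.0 h and 2.0 h



- Weigh two times against each other in this flask: the time in which intermediate C fills and the time in which it drains.
- For the first I treated the rise as one bimolecular step of starting material, the limiting reagent, with partner at 1.50 charges. The reading at 50.0 min gave a logarithmic rate of 0.00638 min⁻¹, so the filling time, the life of starting material at its opening rate, was 52.2 min, and that curve reached 34.2%, 58.3% and 77.5% at the asked times.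
- For the second I replaced the bent curve by its mean over the spring run, 31.6% of the charge, and since target stayed at zero within one scatter, I kept 13.2 h as the estimated loss time: mean intermediate C times elapsed time, divided by the amount gone, for which I allowed one scatter.
- With the loss time longer than the filling time, I took the mean 51.8% over the flask's course, which allowed a loss of 7.9 percentage points by 2.0 h, and I committed to 34.2%, 58.3% and 69.6% to 77.5%.
- The forecast gave 33%, 57% and 72%, choosing to “widen its range on the low side”; the simulation gave 34.9%, 58.2% and 72.3%.

    starting material + partner ⇌ intermediate A (K = 0.380 L mol⁻¹, k = 0.0150 L mol⁻¹ min⁻¹)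
    intermediate A → intermediate B (k = 0.00400 min⁻¹)
    partner + intermediate B → side product (k = 0.00330 L mol⁻¹ min⁻¹)
    intermediate A → intermediate C (k = 0.440 min⁻¹)
    partner + intermediate C → intermediate D (k = 0.00130 L mol⁻¹ min⁻¹)
    intermediate D → target (k = 0.00220 min⁻¹)

- At 2.00 h the flask made intermediate C 2.90 times as fast as it used it up. By then intermediate D held 6.37% and target 0.778%, and that 7.15% over the mean of 51.8% made a loss time of 14.5 h, beside the carried 13.2 h.

The runs were generated by integration with made-up constants.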